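**Strategy.** The route rests on cutting both bonds that join the pyran ring to ring A, C4–C4a and O1–C8a. The four atoms O1–C2–C3=C4, with the C2 stereocentre, are taken intact from (S)-linalool and stored as a cyclic (Z)-alkenylboronic half acid (a 1,2-oxaborole); ring A is a 3-iodo-4-fluoroacetophenone. The key step exploits that C8a is para to the C6 ketone and C4a is its neighbour: Suzuki coupling at the C4a iodide delivers the alkene cis to the ring, and the tertiary alkoxide then displaces the C8a fluoride by SNAr in the same pot. Aldol condensation and MOM cleavage complete the chalcone.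

Key step: step 8

Remark: (S)-(+)-linalool (coriandrol) of high enantiomeric purity is assumed to be purchasable. Its carbinol carbon becomes C2 of the target with the same spatial arrangement, and the descriptor stays S. Atom numbers follow 2H-chromene numbering.

**Ring A fragment**

Step 1
Reactants: 1 1-(4-fluoro-2-hydroxyphenyl)ethanone
Product: 3 1-(4-fluoro-2,5-dihydroxyphenyl)ethanone, via aryl sulfate monoester 2 (not isolated)
Conditions: K2S2O8, KOH (aq), 15 °C; then HCl (aq), 90 °C
Reagents that add atoms: potassium peroxodisulfate [K+].[K+].[O-]S(=O)(=O)OOS(=O)(=O)[O-]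
Why: Elbs persulfate oxidation, in which the phenoxide attacks the peroxide oxygen through its only free para carbon and the resulting aryl sulfate is hydrolysed by acid to the hydroquinone.

Step 2
Reactants: 3 1-(4-fluoro-2,5-dihydroxyphenyl)ethanone
Product: 4 1-[4-fluoro-2-hydroxy-5-(methoxymethoxy)phenyl]ethanone
Conditions: MOMCl (1.05 equiv), iPr2NEt, CH2Cl2, 0 °C
Reagents that add atoms: chloromethyl methyl ether COCCl
Why: O-alkylation (Williamson type) should take place only at the 5-hydroxyl, because the 2-hydroxyl is held in a hydrogen bond to the acetyl group.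

Step 3
Reactants: 4 1-[4-fluoro-2-hydroxy-5-(methoxymethoxy)phenyl]ethanone
Product: 5 1-[4-fluoro-2-hydroxy-3-iodo-5-(methoxymethoxy)phenyl]ethanone
Conditions: BnMe3N ICl2, NaHCO3, CH2Cl2/MeOH, rt
Reagents that add atoms: benzyltrimethylammonium dichloroiodate C[N+](C)(C)Cc1ccccc1.Cl[I-]Cl
Why: Electrophilic aromatic iodination directed by the free phenol, whose para position is blocked, so iodine should enter the ortho carbon between hydroxyl and fluorine; the buffered medium spares the MOM ether.

Step 4
Reactants: 5 1-[4-fluoro-2-hydroxy-3-iodo-5-(methoxymethoxy)phenyl]ethanone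
Product: 6 1-[4-fluoro-3-iodo-2,5-bis(methoxymethoxy)phenyl]ethanone
Conditions: NaH (1.1 equiv), DMF, 0 °C; then MOMCl, 0 °C to rt
Reagents that add atoms: chloromethyl methyl ether COCCl
Why: Williamson etherification of the sodium phenoxide, which overcomes the hydrogen bond and the crowding by iodine; capping this phenol keeps ring A electron-poor for step 8.

**Pyran fragment**

Step 5
Reactants: 7 (S)-linalool
Product: 8 (3S)-5-(3,3-dimethyloxiran-2-yl)-3-methylpent-1-en-3-ol (both epimers at the oxirane carbon)
Conditions: mCPBA (1.05 equiv), NaHCO3, CH2Cl2, 0 °C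
Reagents that add atoms: 3-chloroperoxybenzoic acid OOC(=O)c1cccc(Cl)c1
Why: Prilezhaev epoxidation should pick the electron-rich trisubstituted alkene over the vinyl group, and the buffer suppresses acid-triggered cyclisation to linalool oxides; the new oxirane stereocentre is uncontrolled but is erased in step 6.

Step 6
Reactants: 8 (3S)-5-(3,3-dimethyloxiran-2-yl)-3-methylpent-1-en-3-ol
Product: 9 (6S)-2,6-dimethyloct-7-ene-2,6-diol
Conditions: LiAlH4, THF, 0 °C to rt; aqueous work-up
Reagents that add atoms: none
Why: SN2 opening of the trisubstituted epoxide by hydride at its less substituted carbon should leave the oxygen on the dimethyl-substituted carbon as the tertiary alcohol.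

Step 7
Reactants: 9 (6S)-2,6-dimethyloct-7-ene-2,6-diol
Product: 12 (5S)-5-(4-hydroxy-4-methylpentyl)-5-methyl-1,2-oxaborol-2(5H)-ol, via allyl vinylboronate 10 (not isolated), via butyl oxaborole ester 11 (not isolated)
Conditions: dibutyl vinylboronate (1.3 equiv), CH2Cl2, rt, evaporate; second-generation Grubbs catalyst RuCl2(=CHPh)(H2IMes)(PCy3) (5 mol %), CH2Cl2 (0.02 M), 40 °C; then THF/H2O
Reagents that add atoms: dibutyl vinylboronate C=CB(OCCCC)OCCCC; water O
Why: Boron-tethered ring-closing metathesis: transesterification links the vinylboron unit to the allylic oxygen, loss of ethene closes the five-membered ring and fixes the alkene as Z, and reversible boron exchange between the two hydroxyls funnels material through the allylic ester; the carbinol stereocentre is not touched.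

**Union and completion**

Step 8
Reactants: 6 1-[4-fluoro-3-iodo-2,5-bis(methoxymethoxy)phenyl]ethanone; 12 (5S)-5-(4-hydroxy-4-methylpentyl)-5-methyl-1,2-oxaborol-2(5H)-ol
Product: 14 1-[(2S)-2-(4-hydroxy-4-methylpentyl)-5,8-bis(methoxymethoxy)-2-methyl-2H-chromen-6-yl]ethanone, via Z-allylic alcohol 13 (not isolated)
Conditions: Pd(OAc)2 (5 mol %), SPhos (10 mol %), Cs2CO3 (4 equiv), degassed DMF/H2O (20:1), 70 °C; then 110 °C in the same pot
Reagents that add atoms: none
Why: Zerovalent palladium should insert into the C–I bond only, transmetalation from the hydroxyboronate of 12 and reductive elimination form C4–C4a with retention of the Z geometry, and the tertiary alkoxide thus released next to the ring adds to C8a and expels fluoride through a Meisenheimer anion stabilised by the para C6 ketone, forming O1–C8a. The closest known reactions are the Suzuki–Miyaura coupling of cyclic alkenylboronic half acids and the intramolecular SNAr etherification of ketone-activated aryl fluorides, run here as a domino annulation. The pyran ring closes in a 6-exo-trig addition to the arene. No stereocentre is formed, and C2 keeps its configuration because none of its four bonds takes part. The step needs chemoselectivity between the two halides, secured by their orthogonal reactivity (oxidative addition at iodide, addition–elimination at fluoride), and ring closure faster than attack by hydroxide or another alkoxide, secured by the cis alkene that holds O1 beside C8a. The two MOM ethers keep both phenols from forming phenoxides that would switch off the SNAr.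

Step 9
Reactants: 14 1-[(2S)-2-(4-hydroxy-4-methylpentyl)-5,8-bis(methoxymethoxy)-2-methyl-2H-chromen-6-yl]ethanone; 15 4-(methoxymethoxy)benzaldehyde
Product: 16 (2E)-1-[(2S)-2-(4-hydroxy-4-methylpentyl)-5,8-bis(methoxymethoxy)-2-methyl-2H-chromen-6-yl]-3-[4-(methoxymethoxy)phenyl]prop-2-en-1-one
Conditions: KOH (aq), EtOH, rt
Reagents that add atoms: none
Why: Claisen–Schmidt condensation of the methyl ketone enolate with the non-enolisable aldehyde, where E1cB loss of water should give the conjugated E enone; MOM ethers, chromene and tertiary alcohol are stable to base.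

Step 10
Reactants: 16 (2E)-1-[(2S)-2-(4-hydroxy-4-methylpentyl)-5,8-bis(methoxymethoxy)-2-methyl-2H-chromen-6-yl]-3-[4-(methoxymethoxy)phenyl]prop-2-en-1-one
Product: 17 (2E)-1-[(2S)-5,8-dihydroxy-2-(4-hydroxy-4-methylpentyl)-2-methyl-2H-chromen-6-yl]-3-(4-hydroxyphenyl)prop-2-en-1-one
Conditions: HCl (3 M aq)/MeOH, degassed, argon, rt
Reagents that add atoms: none
Why: Acid-catalysed acetal exchange with methanol should remove all three MOM groups at room temperature, at which the non-allylic tertiary alcohol, the chromene and the E enone should persist; the hydroquinone is kept from air oxidation by the acidic, oxygen-free medium.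

**Compound list**

1 | 1-(4-fluoro-2-hydroxyphenyl)ethanone | CC(=O)c1ccc(F)cc1O | starting material
2 | potassium 5-acetyl-2-fluoro-4-hydroxyphenyl sulfate | CC(=O)c1cc(OS(=O)(=O)[O-])c(F)cc1O.[K+] | intermediate (not isolated)
3 | 1-(4-fluoro-2,5-dihydroxyphenyl)ethanone | CC(=O)c1cc(O)c(F)cc1O | intermediate
4 | 1-[4-fluoro-2-hydroxy-5-(methoxymethoxy)phenyl]ethanone | CC(=O)c1cc(OCOC)c(F)cc1O | intermediate
5 | 1-[4-fluoro-2-hydroxy-3-iodo-5-(methoxymethoxy)phenyl]ethanone | CC(=O)c1cc(OCOC)c(F)c(I)c1O | intermediate
6 | 1-[4-fluoro-3-iodo-2,5-bis(methoxymethoxy)phenyl]ethanone | CC(=O)c1cc(OCOC)c(F)c(I)c1OCOC | intermediate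
7 | (S)-linalool, (3S)-3,7-dimethylocta-1,6-dien-3-ol | CC(C)=CCC[C@](C)(O)C=C | starting material
8 | (3S)-5-(3,3-dimethyloxiran-2-yl)-3-methylpent-1-en-3-ol, both epimers at the oxirane carbon | CC1(C)OC1CC[C@](C)(O)C=C | intermediate
9 | (6S)-2,6-dimethyloct-7-ene-2,6-diol | CC(C)(O)CCC[C@](C)(O)C=C | intermediate
10 | butyl (3S)-7-hydroxy-3,7-dimethyloct-1-en-3-yl ethenylboronate | CC(C)(O)CCC[C@](C)(OB(C=C)OCCCC)C=C | intermediate (not isolated)
11 | (5S)-2-butoxy-5-(4-hydroxy-4-methylpentyl)-5-methyl-2,5-dihydro-1,2-oxaborole | CC(C)(O)CCC[C@@]1(C)C=CB(OCCCC)O1 | intermediate (not isolated)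
12 | (5S)-5-(4-hydroxy-4-methylpentyl)-5-methyl-1,2-oxaborol-2(5H)-ol | CC(C)(O)CCC[C@@]1(C)C=CB(O)O1 | intermediate
13 | 1-{3-[(1Z,3S)-3,7-dihydroxy-3,7-dimethyloct-1-en-1-yl]-4-fluoro-2,5-bis(methoxymethoxy)phenyl}ethanone | CC(C)(O)CCC[C@](C)(O)/C=C\c1c(F)c(OCOC)cc(C(C)=O)c1OCOC | intermediate (not isolated)
14 | 1-[(2S)-2-(4-hydroxy-4-methylpentyl)-5,8-bis(methoxymethoxy)-2-methyl-2H-chromen-6-yl]ethanone | CC(C)(O)CCC[C@@]1(C)C=Cc2c(OCOC)c(C(C)=O)cc(OCOC)c2O1 | intermediate
15 | 4-(methoxymethoxy)benzaldehyde | COCOc1ccc(C=O)cc1 | starting material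
16 | (2E)-1-[(2S)-2-(4-hydroxy-4-methylpentyl)-5,8-bis(methoxymethoxy)-2-methyl-2H-chromen-6-yl]-3-[4-(methoxymethoxy)phenyl]prop-2-en-1-one | CC(C)(O)CCC[C@@]1(C)C=Cc2c(OCOC)c(C(=O)/C=C/c3ccc(OCOC)cc3)cc(OCOC)c2O1 | intermediate
17 | (2E)-1-[(2S)-5,8-dihydroxy-2-(4-hydroxy-4-methylpentyl)-2-methyl-2H-chromen-6-yl]-3-(4-hydroxyphenyl)prop-2-en-1-one (CNP0322520.1) | CC(C)(O)CCC[C@@]1(C)C=Cc2c(O)c(C(=O)/C=C/c3ccc(O)cc3)cc(O)c2O1 | target

**Totals**

Total step count: 10. Longest linear sequence: 7 steps (steps 1–4, then 8–10); the linalool branch is 3 steps before the union.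

**Steps most likely to fail**

Step 8. The ring closure may not follow the coupling: under hot carbonate the acetyl group can be deprotonated to an enolate that makes ring A too electron-rich for SNAr, and hydroxide may then displace the fluoride instead. Fallback: the coupling is run alone at 60 °C and stopped at 13, which is isolated. 13 is condensed first with 15 (KOH, EtOH, 0 °C to rt) to give (2E)-1-{3-[(1Z,3S)-3,7-dihydroxy-3,7-dimethyloct-1-en-1-yl]-4-fluoro-2,5-bis(methoxymethoxy)phenyl}-3-[4-(methoxymethoxy)phenyl]prop-2-en-1-one F4. Its ketone no longer carries an acidic methyl group and activates the fluoride fully. Deprotonation of the alcohols with KN(SiMe3)2 (THF, 0 °C) should then close the pyran ring by SNAr, and the route is rejoined at 16.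

Step 7. The metathesis may stall, because the tertiary borate ester forms in an unfavourable equilibrium and both alkenes are slow partners (a vinylboron unit and a vinyl group on a fully substituted carbon). Fallback from 9: ozonolysis of the vinyl group (O3, CH2Cl2/MeOH, −78 °C; Me2S) gives (2S)-2,6-dihydroxy-2,6-dimethylheptanal F1. Homologation with the Ohira–Bestmann reagent (K2CO3, MeOH) gives (3S)-3,7-dimethyloct-1-yne-3,7-diol F2. Z-selective hydroboration of the terminal alkyne through a rhodium vinylidene (catecholborane in excess, [RhCl(cod)]2, P(iPr)3, Et3N, cyclohexane, rt) gives 2-[(1Z,3S)-3,7-dihydroxy-3,7-dimethyloct-1-en-1-yl]-1,3,2-benzodioxaborole F3. Aqueous work-up hydrolyses F3 and the free boronic acid cyclises onto the neighbouring hydroxyl, rejoining the route at 12.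

Step 10. Cleavage of three aryl MOM ethers on the finished chalcone may be accompanied by acid-promoted cyclisation of the 2′-hydroxychalcone to the flavanone, addition of methanol to the enone, or ionisation of the tertiary alcohol. Fallback from 14: the two MOM groups are removed at the ketone stage, where no enone is present (HCl, MeOH, rt), to give 1-[(2S)-5,8-dihydroxy-2-(4-hydroxy-4-methylpentyl)-2-methyl-2H-chromen-6-yl]ethanone F5. Claisen–Schmidt condensation with commercial 4-(tetrahydro-2H-pyran-2-yloxy)benzaldehyde (KOH, EtOH, strictly under argon) gives (2E)-1-[(2S)-5,8-dihydroxy-2-(4-hydroxy-4-methylpentyl)-2-methyl-2H-chromen-6-yl]-3-[4-(tetrahydro-2H-pyran-2-yloxy)phenyl]prop-2-en-1-one F6. The THP acetal is then cleaved under much milder acid (pyridinium p-toluenesulfonate, MeOH, rt) to give 17.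

**Further compounds**

F1 | step 7 | (2S)-2,6-dihydroxy-2,6-dimethylheptanal | CC(C)(O)CCC[C@](C)(O)C=O
F2 | step 7 | (3S)-3,7-dimethyloct-1-yne-3,7-diol | CC(C)(O)CCC[C@](C)(O)C#C
F3 | step 7 | 2-[(1Z,3S)-3,7-dihydroxy-3,7-dimethyloct-1-en-1-yl]-1,3,2-benzodioxaborole | CC(C)(O)CCC[C@](C)(O)/C=C\B1Oc2ccccc2O1
F4 | step 8 | (2E)-1-{3-[(1Z,3S)-3,7-dihydroxy-3,7-dimethyloct-1-en-1-yl]-4-fluoro-2,5-bis(methoxymethoxy)phenyl}-3-[4-(methoxymethoxy)phenyl]prop-2-en-1-one | CC(C)(O)CCC[C@](C)(O)/C=C\c1c(F)c(OCOC)cc(C(=O)/C=C/c2ccc(OCOC)cc2)c1OCOC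
F5 | step 10 | 1-[(2S)-5,8-dihydroxy-2-(4-hydroxy-4-methylpentyl)-2-methyl-2H-chromen-6-yl]ethanone | CC(C)(O)CCC[C@@]1(C)C=Cc2c(O)c(C(C)=O)cc(O)c2O1
F6 | step 10 | (2E)-1-[(2S)-5,8-dihydroxy-2-(4-hydroxy-4-methylpentyl)-2-methyl-2H-chromen-6-yl]-3-[4-(tetrahydro-2H-pyran-2-yloxy)phenyl]prop-2-en-1-one | CC(C)(O)CCC[C@@]1(C)C=Cc2c(O)c(C(=O)/C=C/c3ccc(OC4CCCCO4)cc3)cc(O)c2O1
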